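The plan closes the pyran ring (ring C) of the isoflavan late, by joining the methylene C4 to the aromatic carbon C4a of ring A. It exploits the fact that C4 is a CH2 group next to the only stereocentre, C3, which bears hydrogen and the ring B aryl group: an open-chain aryl 2-arylallyl ether already holds every atom of the core. In one flask, CuH-catalysed enantioselective hydroboration of its 1,1-disubstituted alkene sets C3 and creates a primary C4–boron bond, and an intramolecular Suzuki–Miyaura coupling then joins C4 to the brominated C4a. The C8 aldehyde is carried, masked, from a symmetrical phloroglucinaldehyde, which fixes the ring A pattern.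

Key step: step 8

Remark on the chemistry: isoflavan numbering is used throughout (O1, C2, C3, C4, C4a, C5 to C8, C8a; ring A is the benzo ring, ring B the pendant aryl group, ring C the pyran) and the target is the (3R) isomer; 1 and 7 are taken as catalogue compounds; the sense of induction of the copper catalyst is to be confirmed on the first run, the route being written for (R)-DTBM-SEGPHOS and its mirror image being used if hydride is found to add to the other face.

Step 1
Reactants: 1 1,3-bis(methoxymethoxy)benzene; 2 1-bromo-3-methylbut-2-ene (prenyl bromide)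
Product: 3 1,3-bis(methoxymethoxy)-2-(3-methylbut-2-en-1-yl)benzene
Conditions: n-BuLi, THF, 0 °C → rt; then CuI (10 mol%), 2, −40 °C → rt
Reagents that add atoms: none
Why: Directed ortho-metalation removes the hydrogen flanked by both MOM ethers, and the aryllithium, through its cuprate, is alkylated at the primary carbon of prenyl bromide (SN2).

Step 2
Reactants: 3 1,3-bis(methoxymethoxy)-2-(3-methylbut-2-en-1-yl)benzene
Product: 4 2-[2,4-bis(methoxymethoxy)-3-(3-methylbut-2-en-1-yl)phenyl]-4,4,5,5-tetramethyl-1,3,2-dioxaborolane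
Conditions: n-BuLi, TMEDA, THF, −20 → 0 °C; then i-PrOBpin, −78 °C → rt; aq NH4Cl
Reagents that add atoms: 2-isopropoxy-4,4,5,5-tetramethyl-1,3,2-dioxaborolane, CC(C)OB1OC(C)(C)C(C)(C)O1
Why: A second MOM-directed ortho-metalation at one of the two equivalent ring positions next to a MOM ether, followed by borylation of the aryllithium, should give a single aryl boronate because 3 is symmetrical.

Step 3
Reactants: 4 2-[2,4-bis(methoxymethoxy)-3-(3-methylbut-2-en-1-yl)phenyl]-4,4,5,5-tetramethyl-1,3,2-dioxaborolane; 5 2-bromoprop-2-en-1-ol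
Product: 6 2-[2,4-bis(methoxymethoxy)-3-(3-methylbut-2-en-1-yl)phenyl]prop-2-en-1-ol
Conditions: Pd(dppf)Cl2 (3 mol%), K2CO3, 1,4-dioxane/H2O, 80 °C
Reagents that add atoms: none
Why: Suzuki–Miyaura coupling of the aryl boronate with the vinyl bromide builds the 2-arylallyl alcohol; the free hydroxyl and the prenyl alkene are inert.

Step 4
Reactants: 7 2,6-dihydroxy-4-methoxybenzaldehyde
Product: 8 2-hydroxy-4-methoxy-6-(methoxymethoxy)benzaldehyde
Conditions: MOMCl (1.05 equiv), i-Pr2NEt, CH2Cl2, 0 °C
Reagents that add atoms: chloromethyl methyl ether, COCCl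
Why: O-Alkoxymethylation of the symmetrical diol should stop after one ether, because the remaining hydroxyl is held in a hydrogen bond to the aldehyde and reacts far more slowly.

Step 5
Reactants: 8 2-hydroxy-4-methoxy-6-(methoxymethoxy)benzaldehyde
Product: 9 3-bromo-2-hydroxy-4-methoxy-6-(methoxymethoxy)benzaldehyde
Conditions: NBS (1.0 equiv), i-Pr2NH (10 mol%), CH2Cl2, −20 → 0 °C
Reagents that add atoms: N-bromosuccinimide, O=C1CCC(=O)N1Br
Why: Electrophilic aromatic bromination under amine catalysis is ortho-selective for phenols, and the chelated hydroxyl should direct bromine to its own ortho position, the carbon that becomes C4a next to the oxygen that becomes O1.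

Step 6
Reactants: 6 2-[2,4-bis(methoxymethoxy)-3-(3-methylbut-2-en-1-yl)phenyl]prop-2-en-1-ol; 9 3-bromo-2-hydroxy-4-methoxy-6-(methoxymethoxy)benzaldehyde
Product: 10 3-bromo-2-({2-[2,4-bis(methoxymethoxy)-3-(3-methylbut-2-en-1-yl)phenyl]prop-2-en-1-yl}oxy)-4-methoxy-6-(methoxymethoxy)benzaldehyde
Conditions: PPh3, DIAD, THF, 0 °C → rt
Reagents that add atoms: none
Why: Mitsunobu etherification of the acidic phenol with the primary allylic alcohol forms the O1–C2 bond; SN2 and SN2' attack lead to the same ether because both ends of the 2-arylallyl unit are CH2 groups.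

Step 7
Reactants: 10 3-bromo-2-({2-[2,4-bis(methoxymethoxy)-3-(3-methylbut-2-en-1-yl)phenyl]prop-2-en-1-yl}oxy)-4-methoxy-6-(methoxymethoxy)benzaldehyde
Product: 11 2-bromo-3-({2-[2,4-bis(methoxymethoxy)-3-(3-methylbut-2-en-1-yl)phenyl]prop-2-en-1-yl}oxy)-4-(dimethoxymethyl)-1-methoxy-5-(methoxymethoxy)benzene
Conditions: HC(OMe)3, MeOH, PPTS (5 mol%), rt; Et3N quench, basic alumina plug, used directly
Reagents that add atoms: trimethyl orthoformate, COC(OC)OC; methanol, CO
Why: Acid-catalysed acetalisation driven by the orthoformate masks the aldehyde, which CuH would otherwise reduce in step 8, and PPTS at room temperature should leave the aryl MOM ethers intact.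

Step 8
Reactants: 11 2-bromo-3-({2-[2,4-bis(methoxymethoxy)-3-(3-methylbut-2-en-1-yl)phenyl]prop-2-en-1-yl}oxy)-4-(dimethoxymethyl)-1-methoxy-5-(methoxymethoxy)benzene
Product: 13 (3R)-3-[2,4-bis(methoxymethoxy)-3-(3-methylbut-2-en-1-yl)phenyl]-8-(dimethoxymethyl)-5-methoxy-7-(methoxymethoxy)chromane, via (R)-alkylboronate 12 (not isolated)
Conditions: CuCl (5 mol%), (R)-DTBM-SEGPHOS (5.5 mol%), KOtBu (10 mol%), HBpin (1.5 equiv), toluene, rt; then MeOH; Pd(OAc)2 (5 mol%), RuPhos (10 mol%), K3PO4, toluene/H2O, 0.03 M, 90 °C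
Reagents that add atoms: pinacolborane, CC1(C)OBOC1(C)C (its boron and pinacol unit sit in 12 only; 13 keeps only the hydrogen at C3)
Why: The chiral CuH complex formed from CuCl, KOtBu and HBpin adds across the 1,1-disubstituted alkene of 11 with copper at the terminal carbon C4 and hydrogen at C3, and σ-bond metathesis with HBpin releases the primary boronate 12; zerovalent palladium then inserts into the C4a–Br bond, the alkyl group is transferred from the base-activated boronate and reductive elimination forms the C4–C4a bond. The closest known reaction types are the CuH-catalysed enantioselective anti-Markovnikov hydroboration of α-substituted styrenes and the intramolecular B-alkyl Suzuki–Miyaura coupling run in the flask of the hydroboration. Ring C closes through a seven-membered oxapalladacycle (Pd, C4a, C8a, O1, C2, C3, C4) whose C(sp2)–C(sp3) reductive elimination gives the six-membered pyran. The new stereocentre C3 is controlled by the chiral bisphosphine on copper, which tells the flat ring B aryl group from the CH2OAr arm and delivers hydride to the Si face of C3; the coupling takes place at C4 and leaves C3 untouched. The step needs reaction at the 1,1-disubstituted alkene and not at the trisubstituted prenyl alkene (secured by sterics), copper at C4 and not at C3 (secured by the hindered tertiary position, which also avoids β-elimination of the aryloxide), and reductive elimination faster than β-hydride elimination of C3–H (secured by the bulky RuPhos ligand and the intramolecular setting). The ring can close only at C4a, because it is the sole brominated carbon and the other position ortho to the ether oxygen, C8, is substituted.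

Step 9
Reactants: 13 (3R)-3-[2,4-bis(methoxymethoxy)-3-(3-methylbut-2-en-1-yl)phenyl]-8-(dimethoxymethyl)-5-methoxy-7-(methoxymethoxy)chromane
Product: 14 (3R)-3-[2,4-dihydroxy-3-(3-methylbut-2-en-1-yl)phenyl]-7-hydroxy-5-methoxychromane-8-carbaldehyde
Conditions: HCl (3 M aq), MeOH/THF, 40 °C, stopped at full conversion
Reagents that add atoms: water, O
Why: Acid-catalysed acetal exchange and hydrolysis should remove the three MOM ethers and the dimethyl acetal in one operation, under conditions kept mild to avoid cyclisation of the prenyl group onto the flanking phenols, and C3 has no pathway for epimerisation.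

Compound list
1 | 1,3-bis(methoxymethoxy)benzene | COCOc1cccc(OCOC)c1 | starting material
2 | 1-bromo-3-methylbut-2-ene | CC(C)=CCBr | starting material
3 | 1,3-bis(methoxymethoxy)-2-(3-methylbut-2-en-1-yl)benzene | COCOc1cccc(OCOC)c1CC=C(C)C | intermediate
4 | 2-[2,4-bis(methoxymethoxy)-3-(3-methylbut-2-en-1-yl)phenyl]-4,4,5,5-tetramethyl-1,3,2-dioxaborolane | COCOc1ccc(B2OC(C)(C)C(C)(C)O2)c(OCOC)c1CC=C(C)C | intermediate
5 | 2-bromoprop-2-en-1-ol | OCC(Br)=C | starting material
6 | 2-[2,4-bis(methoxymethoxy)-3-(3-methylbut-2-en-1-yl)phenyl]prop-2-en-1-ol | OCC(=C)c1ccc(OCOC)c(CC=C(C)C)c1OCOC | intermediate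
7 | 2,6-dihydroxy-4-methoxybenzaldehyde | COc1cc(O)c(C=O)c(O)c1 | starting material
8 | 2-hydroxy-4-methoxy-6-(methoxymethoxy)benzaldehyde | COCOc1cc(OC)cc(O)c1C=O | intermediate
9 | 3-bromo-2-hydroxy-4-methoxy-6-(methoxymethoxy)benzaldehyde | COCOc1cc(OC)c(Br)c(O)c1C=O | intermediate
10 | 3-bromo-2-({2-[2,4-bis(methoxymethoxy)-3-(3-methylbut-2-en-1-yl)phenyl]prop-2-en-1-yl}oxy)-4-methoxy-6-(methoxymethoxy)benzaldehyde | O=Cc1c(OCOC)cc(OC)c(Br)c1OCC(=C)c1ccc(OCOC)c(CC=C(C)C)c1OCOC | intermediate
11 | 2-bromo-3-({2-[2,4-bis(methoxymethoxy)-3-(3-methylbut-2-en-1-yl)phenyl]prop-2-en-1-yl}oxy)-4-(dimethoxymethyl)-1-methoxy-5-(methoxymethoxy)benzene | COC(OC)c1c(OCOC)cc(OC)c(Br)c1OCC(=C)c1ccc(OCOC)c(CC=C(C)C)c1OCOC | intermediate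
12 | 2-{(2R)-3-[2-bromo-6-(dimethoxymethyl)-3-methoxy-5-(methoxymethoxy)phenoxy]-2-[2,4-bis(methoxymethoxy)-3-(3-methylbut-2-en-1-yl)phenyl]propyl}-4,4,5,5-tetramethyl-1,3,2-dioxaborolane (not isolated) | COC(OC)c1c(OCOC)cc(OC)c(Br)c1OC[C@H](CB2OC(C)(C)C(C)(C)O2)c2ccc(OCOC)c(CC=C(C)C)c2OCOC | intermediate
13 | (3R)-3-[2,4-bis(methoxymethoxy)-3-(3-methylbut-2-en-1-yl)phenyl]-8-(dimethoxymethyl)-5-methoxy-7-(methoxymethoxy)chromane | COc1cc(OCOC)c(C(OC)OC)c2c1C[C@H](c1ccc(OCOC)c(CC=C(C)C)c1OCOC)CO2 | intermediate
14 | (3R)-3-[2,4-dihydroxy-3-(3-methylbut-2-en-1-yl)phenyl]-7-hydroxy-5-methoxychromane-8-carbaldehyde | COc1cc(O)c(C=O)c2c1C[C@H](c1ccc(O)c(CC=C(C)C)c1O)CO2 | target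

Total step count: 9. Longest linear sequence: 7 steps (steps 1, 2, 3, 6, 7, 8, 9); steps 4 and 5 form the ring A branch.

Steps most likely to fail

Step 8. After oxidative addition into the hindered, electron-rich C4a–Br bond, transfer of the alkyl group from the pinacol boronate may be slow. Protodebromination, or β-hydride elimination from the alkylpalladium at C3–H, would then give open-chain material and no ring closure. The fallback sets out from 11 and comes back at 13; it keeps the copper-controlled stereocentre but closes the ring through zinc. The hydroboration is run as in step 8 and the boronate 12 is oxidised in the flask (NaBO3·4H2O, THF/H2O, rt) to the primary alcohol (2S)-3-[2-bromo-6-(dimethoxymethyl)-3-methoxy-5-(methoxymethoxy)phenoxy]-2-[2,4-bis(methoxymethoxy)-3-(3-methylbut-2-en-1-yl)phenyl]propan-1-ol F1 (same spatial arrangement at C3; only the descriptor changes with the priorities). Iodination (I2, PPh3, imidazole, CH2Cl2, 0 °C) should give 2-bromo-3-{[(2R)-2-[2,4-bis(methoxymethoxy)-3-(3-methylbut-2-en-1-yl)phenyl]-3-iodopropyl]oxy}-4-(dimethoxymethyl)-1-methoxy-5-(methoxymethoxy)benzene F2. Zinc insertion (Zn dust, LiCl, THF, rt), which should spare the aryl bromide, would give {(2R)-3-[2-bromo-6-(dimethoxymethyl)-3-methoxy-5-(methoxymethoxy)phenoxy]-2-[2,4-bis(methoxymethoxy)-3-(3-methylbut-2-en-1-yl)phenyl]propyl}zinc iodide F3. An intramolecular Negishi coupling (Pd(OAc)2, SPhos, THF, 40 °C) through the faster-transmetalating C4–Zn bond would then form the C4–C4a bond and return to 13.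

Step 5. Bromination may take place para and not ortho to the chelated hydroxyl of 8, which would put bromine next to the MOM ether and not next to the oxygen that becomes O1. The fallback sets out from 7 and 6 and comes back at 10; it inverts the order of events so that this para preference itself places the bromine correctly. Mono-Mitsunobu etherification of the symmetrical diol 7 with 6 (PPh3, DIAD, THF) gives 2-({2-[2,4-bis(methoxymethoxy)-3-(3-methylbut-2-en-1-yl)phenyl]prop-2-en-1-yl}oxy)-6-hydroxy-4-methoxybenzaldehyde F4. Bromination of the highly activated ring (NBS, CH2Cl2, −78 °C) para to the remaining hydroxyl, that is next to the tether oxygen, should give 3-bromo-2-({2-[2,4-bis(methoxymethoxy)-3-(3-methylbut-2-en-1-yl)phenyl]prop-2-en-1-yl}oxy)-6-hydroxy-4-methoxybenzaldehyde F5. MOM protection (MOMCl, i-Pr2NEt, CH2Cl2) returns to 10.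

Step 2. Deprotonation of the doubly activated benzylic and allylic CH2 of the prenyl group may compete with ring metalation and divert the boron electrophile to the side chain. The fallback sets out from 3 and comes back at 4; it replaces deprotonation by electrophilic substitution and a palladium-catalysed borylation. Bromination of 3 (NBS, MeCN, 0 °C) at one of the two equivalent ring positions para to a MOM ether gives 1-bromo-2,4-bis(methoxymethoxy)-3-(3-methylbut-2-en-1-yl)benzene F6. Miyaura borylation (bis(pinacolato)diboron, Pd(dppf)Cl2, KOAc, 1,4-dioxane, 90 °C) returns to 4.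

Further compounds
F1 | step 8 | (2S)-3-[2-bromo-6-(dimethoxymethyl)-3-methoxy-5-(methoxymethoxy)phenoxy]-2-[2,4-bis(methoxymethoxy)-3-(3-methylbut-2-en-1-yl)phenyl]propan-1-ol | COC(OC)c1c(OCOC)cc(OC)c(Br)c1OC[C@H](CO)c2ccc(OCOC)c(CC=C(C)C)c2OCOC
F2 | step 8 | 2-bromo-3-{[(2R)-2-[2,4-bis(methoxymethoxy)-3-(3-methylbut-2-en-1-yl)phenyl]-3-iodopropyl]oxy}-4-(dimethoxymethyl)-1-methoxy-5-(methoxymethoxy)benzene | COC(OC)c1c(OCOC)cc(OC)c(Br)c1OC[C@H](CI)c2ccc(OCOC)c(CC=C(C)C)c2OCOC
F3 | step 8 | {(2R)-3-[2-bromo-6-(dimethoxymethyl)-3-methoxy-5-(methoxymethoxy)phenoxy]-2-[2,4-bis(methoxymethoxy)-3-(3-methylbut-2-en-1-yl)phenyl]propyl}zinc iodide | COC(OC)c1c(OCOC)cc(OC)c(Br)c1OC[C@H](C[Zn]I)c2ccc(OCOC)c(CC=C(C)C)c2OCOC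
F4 | step 5 | 2-({2-[2,4-bis(methoxymethoxy)-3-(3-methylbut-2-en-1-yl)phenyl]prop-2-en-1-yl}oxy)-6-hydroxy-4-methoxybenzaldehyde | O=Cc1c(O)cc(OC)cc1OCC(=C)c1ccc(OCOC)c(CC=C(C)C)c1OCOC
F5 | step 5 | 3-bromo-2-({2-[2,4-bis(methoxymethoxy)-3-(3-methylbut-2-en-1-yl)phenyl]prop-2-en-1-yl}oxy)-6-hydroxy-4-methoxybenzaldehyde | O=Cc1c(O)cc(OC)c(Br)c1OCC(=C)c1ccc(OCOC)c(CC=C(C)C)c1OCOC
F6 | step 2 | 1-bromo-2,4-bis(methoxymethoxy)-3-(3-methylbut-2-en-1-yl)benzene | COCOc1ccc(Br)c(OCOC)c1CC=C(C)C
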